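Assumption: (R)-glyceraldehyde acetonide 1, silyl ether 7, methyl acrylate 14 and angelic acid 21 are bought; germacrane numbering (C1–C15) is used for atoms. The route is a paper design: none of it has been run, and the stereochemical outcomes of steps 11, 15 and 16 are predictions.

## Retrosynthetic overview

1. Target 28 comes from the 1(10)-olefin 27 by a late, substrate-controlled epoxidation; the epoxide ring is formed last and sets C1 and C10.
2. 27 comes from the seco iodo-aldehyde 25 by an electrochemical Ni/Cr-catalysed Nozaki–Hiyama–Kishi closure of C4–C5; the ten-membered ring is formed second and the step sets C5.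
3. 25 comes from aldehyde 13 and bromomethyl butenolide 18 by a zinc Barbier allylation at C7–C8 (sets C7 and C8, unveils the α-methylene lactone), then angeloylation and oxidation at C5.
4. 13 comes from alkyne 7 and iodovinyl oxirane 6 by carboalumination and alanate opening of the epoxide (E-1(10) olefin, C1–C2 bond).
5. 6 and 18 (lactone ring, formed first) both come from (R)-glyceraldehyde acetonide 1, the only source of chirality (C3 and C6).

## Route

Step 1
Reactants: 1 (4R)-2,2-dimethyl-1,3-dioxolane-4-carbaldehyde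
Product: 2 (4S)-4-ethynyl-2,2-dimethyl-1,3-dioxolane
Conditions: Ohira–Bestmann reagent, K2CO3, MeOH, 0 °C to rt
Reagents that add atoms: dimethyl (1-diazo-2-oxopropyl)phosphonate, COP(=O)(OC)C(=[N+]=[N-])C(C)=O
Why: Seyferth–Gilbert homologation in its Ohira–Bestmann form turns the aldehyde into the terminal alkyne under mild carbonate conditions that do not epimerise the α-alkoxy centre, so the bought centre (future C3) is kept.

Step 2
Reactants: 2 (4S)-4-ethynyl-2,2-dimethyl-1,3-dioxolane
Product: 4 (2R)-3-iodobut-3-ene-1,2-diol, via (4R)-4-(1-iodoethenyl)-2,2-dimethyl-1,3-dioxolane 3 (not isolated)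
Conditions: NaI, Me3SiCl, H2O, MeCN, 0 °C to rt; then 1 M HCl, MeOH, rt
Reagents that add atoms: sodium iodide, [Na+].[I-]
Why: Markovnikov hydroiodination of the terminal alkyne by HI made in the flask gives the 2-iodo-1-alkene, and the acidic medium then hydrolyses the acetonide; no bond to the stereocentre is touched.

Step 3
Reactants: 4 (2R)-3-iodobut-3-ene-1,2-diol
Product: 6 (2R)-2-(1-iodoethenyl)oxirane, via primary tosylate 5 (not isolated)
Conditions: TsCl, Et3N, Bu2SnO (2 mol%), CH2Cl2, 0 °C; then K2CO3, MeOH, 0 °C (6 kept as an Et2O solution)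
Reagents that add atoms: none
Why: Tin-catalysed selective sulfonylation of the primary hydroxyl followed by Williamson ring closure; the secondary C–O bond is never broken, so configuration at the future C3 is retained.

Step 4
Reactants: 7 tert-butyl(but-3-yn-1-yloxy)dimethylsilane; 6 (2R)-2-(1-iodoethenyl)oxirane
Product: 11 (3R,5E)-8-{[tert-butyl(dimethyl)silyl]oxy}-2-iodo-6-methylocta-1,5-dien-3-yl acetate, via alkenyldimethylalane 8 (not isolated), via lithium alkenylalanate 9 (not isolated), via aluminate alkoxide 10 (not isolated)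
Conditions: AlMe3 (2 equiv), Cp2ZrCl2 (0.25 equiv), CH2Cl2, rt; evaporate; n-BuLi (1 equiv), hexane, 0 °C; 6, THF, −30 °C to rt; Ac2O, DMAP, 0 °C to rt
Reagents that add atoms: trimethylaluminium, C[Al](C)C; acetic anhydride, CC(=O)OC(C)=O
Why: Negishi zirconium-catalysed syn-carboalumination fixes the E-trisubstituted olefin (methyl and aluminium cis); the lithium alanate then transfers the alkenyl group to the oxirane, where attack at the unsubstituted carbon is expected by analogy with non-Lewis-acidic ate nucleophiles rather than shown for a vinyl oxirane, and the alkoxide is acetylated in the same flask, leaving the bought C3 centre untouched.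

Step 5
Reactants: 11 (3R,5E)-8-{[tert-butyl(dimethyl)silyl]oxy}-2-iodo-6-methylocta-1,5-dien-3-yl acetate
Product: 12 (3R,5E)-8-hydroxy-2-iodo-6-methylocta-1,5-dien-3-yl acetate
Conditions: HF·pyridine, pyridine, THF, 0 °C to rt
Reagents that add atoms: none
Why: Fluoride desilylation of the primary silyl ether; acetate, vinyl iodide and olefin are inert.

Step 6
Reactants: 12 (3R,5E)-8-hydroxy-2-iodo-6-methylocta-1,5-dien-3-yl acetate
Product: 13 (3R,5E)-2-iodo-6-methyl-8-oxoocta-1,5-dien-3-yl acetate
Conditions: Dess–Martin periodinane, CH2Cl2, 0 °C to rt; used at once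
Reagents that add atoms: none
Why: Dess–Martin oxidation under non-basic conditions gives the β,γ-unsaturated aldehyde without moving the olefin into conjugation.

Step 7
Reactants: 1 (4R)-2,2-dimethyl-1,3-dioxolane-4-carbaldehyde; 14 methyl acrylate
Product: 15 methyl 2-{[(4R)-2,2-dimethyl-1,3-dioxolan-4-yl](hydroxy)methyl}prop-2-enoate (both carbinol epimers)
Conditions: DABCO (1 equiv), 1,4-dioxane/H2O 1:1, rt
Reagents that add atoms: none
Why: Morita–Baylis–Hillman reaction attaches C11–C13 to the future C7; the new carbinol centre is removed in step 10, so only the dioxolane centre (future C6) matters and it is retained.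

Step 8
Reactants: 15 methyl 2-{[(4R)-2,2-dimethyl-1,3-dioxolan-4-yl](hydroxy)methyl}prop-2-enoate
Product: 16 (5R)-4-hydroxy-5-(hydroxymethyl)-3-methylideneoxolan-2-one (both 4-epimers)
Conditions: TFA/H2O 4:1, 0 °C to rt; evaporate
Reagents that add atoms: none
Why: Acid hydrolysis of the acetonide followed by lactonisation of the γ-hydroxy ester (five-membered lactone preferred over six) builds the lactone ring with C6 taken from the chiral pool.

Step 9
Reactants: 16 (5R)-4-hydroxy-5-(hydroxymethyl)-3-methylideneoxolan-2-one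
Product: 17 (5R)-5-({[tert-butyl(dimethyl)silyl]oxy}methyl)-4-hydroxy-3-methylideneoxolan-2-one (both 4-epimers)
Conditions: TBSCl (1.05 equiv), imidazole, DMF, −20 °C
Reagents that add atoms: tert-butyldimethylsilyl chloride, CC(C)(C)[Si](C)(C)Cl
Why: Selective silylation of the primary over the secondary allylic hydroxyl.

Step 10
Reactants: 17 (5R)-5-({[tert-butyl(dimethyl)silyl]oxy}methyl)-4-hydroxy-3-methylideneoxolan-2-one
Product: 18 (5S)-3-(bromomethyl)-5-({[tert-butyl(dimethyl)silyl]oxy}methyl)furan-2(5H)-one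
Conditions: NBS, Me2S, CH2Cl2, −20 °C to rt
Reagents that add atoms: N-bromosuccinimide, O=C1CCC(=O)N1Br
Why: Corey–Kim-type bromination with allylic transposition (SN2′), as with Baylis–Hillman alcohols, gives the conjugated butenolide carrying the primary allylic bromide; both carbinol epimers converge and C6 is untouched.

Step 11
Reactants: 13 (3R,5E)-2-iodo-6-methyl-8-oxoocta-1,5-dien-3-yl acetate; 18 (5S)-3-(bromomethyl)-5-({[tert-butyl(dimethyl)silyl]oxy}methyl)furan-2(5H)-one
Product: 20 (3R,5E,8S)-8-[(2S,3R)-2-({[tert-butyl(dimethyl)silyl]oxy}methyl)-4-methylidene-5-oxooxolan-3-yl]-8-hydroxy-2-iodo-6-methylocta-1,5-dien-3-yl acetate, via allylzinc bromide 19 (not isolated)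
Conditions: Zn dust, THF/sat. aq. NH4Cl 2:1, 0 °C to rt, sonication
Reagents that add atoms: none
Why: Zinc Barbier (Dreiding–Schmidt type) allylation in which the allylzinc reacts at its γ-carbon (C7) and regenerates the α-methylene lactone; the aldehyde should add to the ring face anti to the silyloxymethyl group (C7, trans-lactone), and a chair transition state with the ring carbon as the E-disposed γ-substituent predicts the anti carbinol (C8).

Step 12
Reactants: 20 the hydroxy lactone of step 11; 21 angelic acid, (2Z)-2-methylbut-2-enoic acid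
Product: 23 (1S,3E,6R)-6-(acetyloxy)-1-[(2S,3R)-2-({[tert-butyl(dimethyl)silyl]oxy}methyl)-4-methylidene-5-oxooxolan-3-yl]-7-iodo-3-methylocta-3,7-dien-1-yl (2Z)-2-methylbut-2-enoate, via angelic 2,4,6-trichlorobenzoic mixed anhydride 22 (not isolated)
Conditions: 21, 2,4,6-trichlorobenzoyl chloride, Et3N, toluene, rt; then 20, DMAP, rt to 40 °C
Reagents that add atoms: none
Why: Yamaguchi esterification through the mixed anhydride acylates the hindered C8 hydroxyl with retention and is the usual way to make angelates without Z to E isomerisation.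

Step 13
Reactants: 23 the silyl ether of step 12
Product: 24 (1S,3E,6R)-6-(acetyloxy)-1-[(2S,3R)-2-(hydroxymethyl)-4-methylidene-5-oxooxolan-3-yl]-7-iodo-3-methylocta-3,7-dien-1-yl (2Z)-2-methylbut-2-enoate
Conditions: HF·pyridine, pyridine, THF, 0 °C to rt
Reagents that add atoms: none
Why: Buffered fluoride desilylation frees the C5 hydroxyl without touching the three esters.

Step 14
Reactants: 24 the primary alcohol of step 13
Product: 25 (1S,3E,6R)-6-(acetyloxy)-1-[(2S,3R)-2-formyl-4-methylidene-5-oxooxolan-3-yl]-7-iodo-3-methylocta-3,7-dien-1-yl (2Z)-2-methylbut-2-enoate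
Conditions: Dess–Martin periodinane, CH2Cl2, 0 °C to rt; used at once
Reagents that add atoms: none
Why: Dess–Martin oxidation gives the α-acyloxy aldehyde under neutral to weakly acidic conditions that do not epimerise C6.

Step 15
Reactants: 25 the seco iodo-aldehyde of step 14
Product: 27 (1(10)E,3R,5S,6S,7R,8S)-3-acetoxy-8-angeloyloxy-5-hydroxygermacra-1(10),4(15),11(13)-trien-12,6-olide, via trimethylsilyl ether 26 (not isolated)
Conditions: CrCl2 (20 mol%), NiCl2·DME (2 mol%), neocuproine (2.5 mol%), Me3SiCl (2 equiv), LiCl, n-Bu4NBF4, DMF, undivided cell, Al anode, Ni-foam cathode, constant current, syringe-pump addition of 25 to 2 mM, rt; then aq. citric acid, THF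
Reagents that add atoms: none
Why: Proposed new method: the cathode regenerates divalent chromium and zerovalent nickel from catalytic CrCl2 and NiCl2·DME, zerovalent nickel inserts into the C–I bond, the alkenyl group passes to trivalent chromium and adds to the aldehyde, and Me3SiCl releases chromium from the alkoxide so both metals turn over while the Al anode supplies the electrons; in the ring-closing transition state the C6–O bond lies anti to the incoming alkenylchromium and the metal-bound carbonyl oxygen points to the outside of the forming ten-membered ring, which should give the 5S (5,6-threo) carbinol; the closest known reactions are the intermolecular electrochemical Nozaki–Hiyama–Kishi coupling and stoichiometric CrCl2-mediated NHK macrocyclisations, neither of which has been shown as an electrocatalytic ten-membered carbocyclisation.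

Step 16
Reactants: 27 the macrocyclic alcohol of step 15
Product: 28 (1R,3R,5S,6S,7R,8S,10R)-3-acetoxy-8-angeloyloxy-1,10-epoxy-5-hydroxygermacra-4(15),11(13)-dien-12,6-olide (CNP0210054.2)
Conditions: dimethyldioxirane (1.05 equiv, acetone), CH2Cl2, −40 to 0 °C
Reagents that add atoms: dimethyldioxirane, CC1(C)OO1
Why: Dioxirane epoxidation should take only the strained, electron-rich E-1(10) trisubstituted olefin (the other olefins are conjugated to carbonyls or flanked by two allylic C–O bonds) and deliver oxygen to the outer face of the E-cyclodecene, the face selectivity that gives 1β,10α-epoxides from costunolide-type germacranolides, here 1R,10R.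

## Compound list

1 | (4R)-2,2-dimethyl-1,3-dioxolane-4-carbaldehyde | O=C[C@H]1COC(C)(C)O1 | starting material
2 | (4S)-4-ethynyl-2,2-dimethyl-1,3-dioxolane | C#C[C@H]1COC(C)(C)O1 | intermediate
3 | (4R)-4-(1-iodoethenyl)-2,2-dimethyl-1,3-dioxolane | C=C(I)[C@H]1COC(C)(C)O1 | intermediate
4 | (2R)-3-iodobut-3-ene-1,2-diol | C=C(I)[C@H](O)CO | intermediate
5 | (2R)-2-hydroxy-3-iodobut-3-en-1-yl 4-methylbenzenesulfonate | C=C(I)[C@H](O)COS(=O)(=O)c1ccc(C)cc1 | intermediate
6 | (2R)-2-(1-iodoethenyl)oxirane | C=C(I)[C@H]1CO1 | intermediate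
7 | tert-butyl(but-3-yn-1-yloxy)dimethylsilane | C#CCCO[Si](C)(C)C(C)(C)C | starting material
8 | [(1E)-4-{[tert-butyl(dimethyl)silyl]oxy}-2-methylbut-1-en-1-yl]dimethylaluminium | C[Al](C)/C=C(\C)CCO[Si](C)(C)C(C)(C)C | intermediate
9 | lithium butyl[(1E)-4-{[tert-butyl(dimethyl)silyl]oxy}-2-methylbut-1-en-1-yl]dimethylaluminate | [Li+].CCCC[Al-](C)(C)/C=C(\C)CCO[Si](C)(C)C(C)(C)C | intermediate
10 | lithium butyl(dimethyl){[(3R,5E)-8-{[tert-butyl(dimethyl)silyl]oxy}-2-iodo-6-methylocta-1,5-dien-3-yl]oxy}aluminate | [Li+].CCCC[Al-](C)(C)O[C@H](C/C=C(\C)CCO[Si](C)(C)C(C)(C)C)C(I)=C | intermediate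
11 | (3R,5E)-8-{[tert-butyl(dimethyl)silyl]oxy}-2-iodo-6-methylocta-1,5-dien-3-yl acetate | C=C(I)[C@H](OC(C)=O)C/C=C(\C)CCO[Si](C)(C)C(C)(C)C | intermediate
12 | (3R,5E)-8-hydroxy-2-iodo-6-methylocta-1,5-dien-3-yl acetate | C=C(I)[C@H](OC(C)=O)C/C=C(\C)CCO | intermediate
13 | (3R,5E)-2-iodo-6-methyl-8-oxoocta-1,5-dien-3-yl acetate | C=C(I)[C@H](OC(C)=O)C/C=C(\C)CC=O | intermediate
14 | methyl acrylate | C=CC(=O)OC | starting material
15 | methyl 2-{[(4R)-2,2-dimethyl-1,3-dioxolan-4-yl](hydroxy)methyl}prop-2-enoate, both carbinol epimers | C=C(C(=O)OC)C(O)[C@H]1COC(C)(C)O1 | intermediate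
16 | (5R)-4-hydroxy-5-(hydroxymethyl)-3-methylideneoxolan-2-one, both 4-epimers | C=C1C(=O)O[C@H](CO)C1O | intermediate
17 | (5R)-5-({[tert-butyl(dimethyl)silyl]oxy}methyl)-4-hydroxy-3-methylideneoxolan-2-one, both 4-epimers | C=C1C(=O)O[C@H](CO[Si](C)(C)C(C)(C)C)C1O | intermediate
18 | (5S)-3-(bromomethyl)-5-({[tert-butyl(dimethyl)silyl]oxy}methyl)furan-2(5H)-one | BrCC1=C[C@@H](CO[Si](C)(C)C(C)(C)C)OC1=O | intermediate
19 | bromo{[(5S)-5-({[tert-butyl(dimethyl)silyl]oxy}methyl)-2-oxo-2,5-dihydrofuran-3-yl]methyl}zinc | Br[Zn]CC1=C[C@@H](CO[Si](C)(C)C(C)(C)C)OC1=O | intermediate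
20 | (3R,5E,8S)-8-[(2S,3R)-2-({[tert-butyl(dimethyl)silyl]oxy}methyl)-4-methylidene-5-oxooxolan-3-yl]-8-hydroxy-2-iodo-6-methylocta-1,5-dien-3-yl acetate | C=C1C(=O)O[C@H](CO[Si](C)(C)C(C)(C)C)[C@H]1[C@@H](O)C/C(C)=C/C[C@@H](OC(C)=O)C(I)=C | intermediate
21 | angelic acid, (2Z)-2-methylbut-2-enoic acid | C/C=C(/C)C(=O)O | starting material
22 | (2Z)-2-methylbut-2-enoic 2,4,6-trichlorobenzoic anhydride | C/C=C(/C)C(=O)OC(=O)c1c(Cl)cc(Cl)cc1Cl | intermediate
23 | (1S,3E,6R)-6-(acetyloxy)-1-[(2S,3R)-2-({[tert-butyl(dimethyl)silyl]oxy}methyl)-4-methylidene-5-oxooxolan-3-yl]-7-iodo-3-methylocta-3,7-dien-1-yl (2Z)-2-methylbut-2-enoate | C=C1C(=O)O[C@H](CO[Si](C)(C)C(C)(C)C)[C@H]1[C@@H](OC(=O)/C(C)=C\C)C/C(C)=C/C[C@@H](OC(C)=O)C(I)=C | intermediate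
24 | (1S,3E,6R)-6-(acetyloxy)-1-[(2S,3R)-2-(hydroxymethyl)-4-methylidene-5-oxooxolan-3-yl]-7-iodo-3-methylocta-3,7-dien-1-yl (2Z)-2-methylbut-2-enoate | C=C1C(=O)O[C@H](CO)[C@H]1[C@@H](OC(=O)/C(C)=C\C)C/C(C)=C/C[C@@H](OC(C)=O)C(I)=C | intermediate
25 | (1S,3E,6R)-6-(acetyloxy)-1-[(2S,3R)-2-formyl-4-methylidene-5-oxooxolan-3-yl]-7-iodo-3-methylocta-3,7-dien-1-yl (2Z)-2-methylbut-2-enoate | C=C1C(=O)O[C@H](C=O)[C@H]1[C@@H](OC(=O)/C(C)=C\C)C/C(C)=C/C[C@@H](OC(C)=O)C(I)=C | intermediate
26 | (1(10)E,3R,5S,6S,7R,8S)-3-acetoxy-8-angeloyloxy-5-(trimethylsilyloxy)germacra-1(10),4(15),11(13)-trien-12,6-olide | C=C1C(=O)O[C@H]2[C@H]1[C@@H](OC(=O)/C(C)=C\C)C/C(C)=C/C[C@@H](OC(C)=O)C(=C)[C@@H]2O[Si](C)(C)C | intermediate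
27 | (1(10)E,3R,5S,6S,7R,8S)-3-acetoxy-8-angeloyloxy-5-hydroxygermacra-1(10),4(15),11(13)-trien-12,6-olide | C=C1C(=O)O[C@H]2[C@H]1[C@@H](OC(=O)/C(C)=C\C)C/C(C)=C/C[C@@H](OC(C)=O)C(=C)[C@@H]2O | intermediate
28 | (1R,3R,5S,6S,7R,8S,10R)-3-acetoxy-8-angeloyloxy-1,10-epoxy-5-hydroxygermacra-4(15),11(13)-dien-12,6-olide (CNP0210054.2) | C=C1C(=O)O[C@H]2[C@H]1[C@@H](OC(=O)/C(C)=C\C)C[C@@]1(C)O[C@@H]1C[C@@H](OC(C)=O)C(=C)[C@@H]2O | target

## Step count and risks

Total: 16 steps. Longest linear sequence: 12 steps (steps 1–6, then 11–16); the lactone branch (steps 7–10) joins at step 11.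

The three steps most likely to fail:

Step 15 (the proposed new electrochemical ring closure). The ten-membered ring may close in low yield, the alkenylnickel may lose the neighbouring acetate, or the C5 carbinol may form with the wrong configuration. The fallback sets out from 25 and uses only known chemistry. The ring is closed by the classical Nozaki–Hiyama–Kishi reaction with excess CrCl2 and catalytic NiCl2 in degassed DMSO/THF at high dilution, with no demand on the C5 selectivity. This gives 27 together with, or in place of, its C5 epimer, (1(10)E,3R,5R,6S,7R,8S)-3-acetoxy-8-angeloyloxy-5-hydroxygermacra-1(10),4(15),11(13)-trien-12,6-olide F1. F1 (or the mixture) is oxidised with Dess–Martin periodinane to the macrocyclic enone (1(10)E,3R,6S,7R,8S)-3-acetoxy-8-angeloyloxy-5-oxogermacra-1(10),4(15),11(13)-trien-12,6-olide F2. Luche reduction (NaBH4, CeCl3·7H2O, MeOH, −78 °C), with hydride delivered from the ring periphery, then sets C5 and comes back to the route at 27.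

Step 16 (face and site selectivity of the last epoxidation). If the dioxirane delivers oxygen to the wrong face of the 1(10) olefin, the fallback sets out from 27 and puts the oxygen on the opposite face in two known steps. NBS in aqueous THF at 0 °C gives, by anti addition with water attacking the tertiary C10, the bromohydrin (1S,3R,5S,6S,7R,8S,10R)-3-acetoxy-8-angeloyloxy-1-bromo-5,10-dihydroxygermacra-4(15),11(13)-dien-12,6-olide F3. Ag2O in CH2Cl2 then closes the epoxide with inversion at C1, so that the oxygen ends on the face opposite to the one the electrophile attacked, and the route is rejoined at 28.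

Step 11 (configuration of the C8 carbinol in the Barbier coupling). If the coupling of 13 and 18 gives the 8-epimer, (3R,5E,8R)-8-[(2S,3R)-2-({[tert-butyl(dimethyl)silyl]oxy}methyl)-4-methylidene-5-oxooxolan-3-yl]-8-hydroxy-2-iodo-6-methylocta-1,5-dien-3-yl acetate F4, as the main product or in a mixture, the retentive Yamaguchi acylation of step 12 is replaced for that epimer. F4 is esterified with angelic acid 21 under Mitsunobu conditions (PPh3, DIAD, toluene, 0 °C to rt), which inverts C8 while installing the angelate, and the route is rejoined at 23. Both C8 epimers therefore lead to 23.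

Further compounds
F1 | step 15 | (1(10)E,3R,5R,6S,7R,8S)-3-acetoxy-8-angeloyloxy-5-hydroxygermacra-1(10),4(15),11(13)-trien-12,6-olide | C=C1C(=O)O[C@H]2[C@H]1[C@@H](OC(=O)/C(C)=C\C)C/C(C)=C/C[C@@H](OC(C)=O)C(=C)[C@H]2O
F2 | step 15 | (1(10)E,3R,6S,7R,8S)-3-acetoxy-8-angeloyloxy-5-oxogermacra-1(10),4(15),11(13)-trien-12,6-olide | C=C1C(=O)O[C@H]2[C@H]1[C@@H](OC(=O)/C(C)=C\C)C/C(C)=C/C[C@@H](OC(C)=O)C(=C)C2=O
F3 | step 16 | (1S,3R,5S,6S,7R,8S,10R)-3-acetoxy-8-angeloyloxy-1-bromo-5,10-dihydroxygermacra-4(15),11(13)-dien-12,6-olide | C=C1C(=O)O[C@H]2[C@H]1[C@@H](OC(=O)/C(C)=C\C)C[C@@](C)(O)[C@@H](Br)C[C@@H](OC(C)=O)C(=C)[C@@H]2O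
F4 | step 11 | (3R,5E,8R)-8-[(2S,3R)-2-({[tert-butyl(dimethyl)silyl]oxy}methyl)-4-methylidene-5-oxooxolan-3-yl]-8-hydroxy-2-iodo-6-methylocta-1,5-dien-3-yl acetate | C=C1C(=O)O[C@H](CO[Si](C)(C)C(C)(C)C)[C@H]1[C@H](O)C/C(C)=C/C[C@@H](OC(C)=O)C(I)=C
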